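**Strategy.** Ring A is read as a cyclohexene retron: the quaternary ester carbon C4 is bonded to the ring-fusion methine C5, and the enone alkene C1=C10 sits where a diene leaves its new double bond. The route therefore rests on a catalytic enantioselective Diels–Alder reaction that closes ring A by forming C4–C5 (together with C2–C3) between methacrolein and a ring B 1-vinylcyclohexene that already carries C8, C9 and the protected side chain. One operation sets the C4 quaternary centre and C5; the formyl group then becomes the methyl ester and allylic oxidation at C2 completes the enone.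

Key step: step 9

Numbering used throughout (halimane type): ring A = C1–C5 and C10 (C2 ketone, C1=C10 alkene, C4 bearing CH3 and the ester carbon C18); ring B = C5–C10 (C8 bearing CH3, C9 bearing CH3 and the side chain C11–C15, C13 bearing CH3, C15 bearing OH).

Assumption: the antipodes of the two chiral catalysts (phosphoramidite in step 5, oxazaborolidinium in step 9) are taken to be the ones that give the configurations drawn; should the opposite sense be found, the mirror-image catalyst is used.

**Step 1**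
Reactants: 1 (R)-5-methoxy-3-methyl-5-oxopentanoic acid (methyl hydrogen (R)-3-methylglutarate)
Product: 2 methyl (R)-5-hydroxy-3-methylpentanoate
Conditions: BH3·SMe2, THF, 0 °C to rt; MeOH quench
Reagents that add atoms: none
Why: Borane reduces the free carboxylic acid through its acyloxyborane far faster than the methyl ester, so the two ends of the glutarate are differentiated without touching the stereocentre.

**Step 2**
Reactants: 2 methyl (R)-5-hydroxy-3-methylpentanoate
Product: 3 methyl (S)-5-iodo-3-methylpentanoate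
Conditions: PPh3, iodine, imidazole, CH2Cl2, 0 °C to rt
Reagents that add atoms: iodine, II
Why: Appel-type iodination of a primary alcohol through its alkoxyphosphonium salt, with displacement at CH2 only (the descriptor changes by priority, not by inversion).

**Step 3**
Reactants: 3 methyl (S)-5-iodo-3-methylpentanoate
Product: 4 (S)-5-iodo-3-methylpentan-1-ol
Conditions: iBu2AlH (2.2 equiv), CH2Cl2, −78 to 0 °C; Rochelle salt work-up
Reagents that add atoms: none
Why: Aluminium hydride reduction of the ester to the primary alcohol, under which a primary alkyl iodide is inert at low temperature.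

**Step 4**
Reactants: 4 (S)-5-iodo-3-methylpentan-1-ol
Product: 5 (S)-tert-butyl[(5-iodo-3-methylpentyl)oxy]diphenylsilane
Conditions: tert-butyl(chloro)diphenylsilane, imidazole, CH2Cl2, 0 °C to rt
Reagents that add atoms: tert-butyl(chloro)diphenylsilane, CC(C)(C)[Si](Cl)(c1ccccc1)c1ccccc1
Why: Standard silylation of a primary alcohol; imidazole is too weak a base to trigger cyclisation of the iodo alcohol to a tetrahydropyran, and the silyl ether withstands the enolate, Lewis acid and oxidation steps ahead.

**Step 5**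
Reactants: 6 2-methylcyclohex-2-en-1-one
Product: 8 (R)-[(2,3-dimethylcyclohex-1-en-1-yl)oxy]trimethylsilane, via dimethylaluminium enolate 7 (not isolated)
Conditions: Me3Al, copper thiophene-2-carboxylate (CuTC, 2 mol%), chiral BINOL-derived phosphoramidite (4 mol%), Et2O, −30 °C; then trimethylsilyl triflate, −30 °C to rt
Reagents that add atoms: trimethylaluminium, C[Al](C)C; trimethylsilyl trifluoromethanesulfonate, C[Si](C)(C)OS(=O)(=O)C(F)(F)F
Why: Copper-catalysed asymmetric conjugate addition to a 2-substituted cyclohexenone, in which the chiral phosphoramidite–copper complex selects the enone face and sets C8 (R), and the regiodefined aluminium enolate is captured on oxygen before it can equilibrate.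

**Step 6**
Reactants: 8 (R)-[(2,3-dimethylcyclohex-1-en-1-yl)oxy]trimethylsilane, 5 (S)-tert-butyl[(5-iodo-3-methylpentyl)oxy]diphenylsilane
Product: 10 (2S,3R)-2-[(3R)-5-{[tert-butyl(diphenyl)silyl]oxy}-3-methylpentyl]-2,3-dimethylcyclohexan-1-one, via lithium enolate 9 (not isolated)
Conditions: MeLi, THF, 0 °C to rt; then HMPA, iodide 5, −78 °C to rt
Reagents that add atoms: none
Why: Regiospecific enolate alkylation: MeLi cleaves the Si–O bond to unmask the tetrasubstituted lithium enolate, which is C-alkylated by the primary iodide on the face anti to the neighbouring C8 methyl group, setting the C9 quaternary centre (S) with the two ring methyls cis.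

**Step 7**
Reactants: 10 (2S,3R)-2-[(3R)-5-{[tert-butyl(diphenyl)silyl]oxy}-3-methylpentyl]-2,3-dimethylcyclohexan-1-one
Product: 12 (5R,6S)-6-[(3R)-5-{[tert-butyl(diphenyl)silyl]oxy}-3-methylpentyl]-5,6-dimethylcyclohex-1-en-1-yl trifluoromethanesulfonate, via potassium enolate 11 (not isolated)
Conditions: KN(SiMe3)2, THF, −78 °C; then N-phenyl-bis(trifluoromethanesulfonimide), −78 to 0 °C
Reagents that add atoms: N-phenyl-bis(trifluoromethanesulfonimide), O=S(=O)(N(c1ccccc1)S(=O)(=O)C(F)(F)F)C(F)(F)F
Why: Enol triflate formation; the ketone can enolise only towards C5 because C9 is quaternary, so a single regioisomer forms and no stereocentre is at risk.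

**Step 8**
Reactants: 12 (5R,6S)-6-[(3R)-5-{[tert-butyl(diphenyl)silyl]oxy}-3-methylpentyl]-5,6-dimethylcyclohex-1-en-1-yl trifluoromethanesulfonate
Product: 13 tert-butyl{[(3R)-5-[(1S,6R)-1,6-dimethyl-2-vinylcyclohex-2-en-1-yl]-3-methylpentyl]oxy}diphenylsilane
Conditions: tributyl(vinyl)stannane, Pd(PPh3)4 (5 mol%), LiCl, THF, 65 °C
Reagents that add atoms: tributyl(vinyl)stannane, C=C[Sn](CCCC)(CCCC)CCCC
Why: Stille coupling of an alkenyl triflate (chloride-assisted transmetallation) installs C1 and C2 and gives the 1-vinylcyclohexene diene.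

**Step 9**
Reactants: 13 tert-butyl{[(3R)-5-[(1S,6R)-1,6-dimethyl-2-vinylcyclohex-2-en-1-yl]-3-methylpentyl]oxy}diphenylsilane, 14 methacrolein (2-methylprop-2-enal)
Product: 15 (1S,5S,6R,8aS)-5-[(3R)-5-{[tert-butyl(diphenyl)silyl]oxy}-3-methylpentyl]-1,5,6-trimethyl-1,2,3,5,6,7,8,8a-octahydronaphthalene-1-carbaldehyde
Conditions: (S)-B-o-tolyl diphenylprolinol oxazaborolidine (20 mol%) activated with Tf2NH (18 mol%), methacrolein (5 equiv), CH2Cl2, −78 to −40 °C
Reagents that add atoms: none
Why: The protonated oxazaborolidine binds the formyl oxygen of 14 (with the formyl C–H···O contact that fixes the s-trans enal), and a concerted but asynchronous [4+2] cycloaddition follows in which the dienophile CH2 (C3) bonds ahead to the unhindered vinyl terminus C2 while the α-carbon C4 closes onto ring carbon C5. The closest known reaction type is the oxazaborolidinium-catalysed Diels–Alder reaction of 2-substituted acroleins with 1-vinylcycloalkene dienes, and Lewis-acid cycloadditions of 2-methylacrylic dienophiles to 6,6-disubstituted 1-vinylcyclohexenes are expected to follow the same "ortho" regiochemistry. Ring A is closed in a suprafacial–suprafacial six-membered cycloaddition that forms C4–C5 and C2–C3 and leaves the new alkene at C1=C10. The quaternary centre C4 is set by the catalyst, which leaves only the Re face of the α-carbon of 14 open, and C5 is set relative to C4 by the exo placement of the catalyst-bound formyl group that 2-substituted acroleins adopt (here the endo site also lies under the congested C10–C9 region), so that CHO and H-5 end up cis. The step needs ortho regiochemistry, exo topology and attack on the diene face syn to the C9 methyl: the first is secured by the more nucleophilic, less hindered CH2 terminus and the allyl-cation-like charge spread over C1–C10–C5, and the last follows from the other two because Re-face attack in an exo array can only engage that diene face, so the weak intrinsic bias of C9 (CH3 against CH2CH2R) is not relied on. The quaternary C9 also favours the reactive s-cis diene, since the s-trans rotamer pushes the vinyl CH2 against the C9 substituents.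

**Step 10**
Reactants: 15 (1S,5S,6R,8aS)-5-[(3R)-5-{[tert-butyl(diphenyl)silyl]oxy}-3-methylpentyl]-1,5,6-trimethyl-1,2,3,5,6,7,8,8a-octahydronaphthalene-1-carbaldehyde
Product: 16 (1S,5S,6R,8aS)-5-[(3R)-5-{[tert-butyl(diphenyl)silyl]oxy}-3-methylpentyl]-1,5,6-trimethyl-1,2,3,5,6,7,8,8a-octahydronaphthalene-1-carboxylic acid
Conditions: NaClO2, NaH2PO4, 2-methylbut-2-ene, t-BuOH/H2O, rt
Reagents that add atoms: sodium chlorite, [Na+].[O-]Cl=O
Why: Pinnick oxidation of a non-enolisable neopentyl aldehyde by chlorous acid, with 2-methylbut-2-ene removing hypochlorous acid so that the C1=C10 alkene is spared.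

**Step 11**
Reactants: 16 (1S,5S,6R,8aS)-5-[(3R)-5-{[tert-butyl(diphenyl)silyl]oxy}-3-methylpentyl]-1,5,6-trimethyl-1,2,3,5,6,7,8,8a-octahydronaphthalene-1-carboxylic acid
Product: 17 methyl (1S,5S,6R,8aS)-5-[(3R)-5-{[tert-butyl(diphenyl)silyl]oxy}-3-methylpentyl]-1,5,6-trimethyl-1,2,3,5,6,7,8,8a-octahydronaphthalene-1-carboxylate
Conditions: MeI, K2CO3, DMF, rt
Reagents that add atoms: iodomethane, CI
Why: O-alkylation of the carboxylate at the unhindered methyl carbon avoids acyl substitution at the hindered quaternary carbonyl.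

**Step 12**
Reactants: 17 methyl (1S,5S,6R,8aS)-5-[(3R)-5-{[tert-butyl(diphenyl)silyl]oxy}-3-methylpentyl]-1,5,6-trimethyl-1,2,3,5,6,7,8,8a-octahydronaphthalene-1-carboxylate
Product: 18 methyl (1S,5S,6R,8aS)-5-[(3R)-5-{[tert-butyl(diphenyl)silyl]oxy}-3-methylpentyl]-1,5,6-trimethyl-3-oxo-1,2,3,5,6,7,8,8a-octahydronaphthalene-1-carboxylate
Conditions: Rh2(cap)4 (dirhodium tetracaprolactamate, 1 mol%), t-BuOOH (5 equiv), K2CO3, CH2Cl2, rt to 40 °C
Reagents that add atoms: tert-butyl hydroperoxide, CC(C)(C)OO
Why: Radical allylic oxidation by tert-butylperoxyl radicals at C2, the allylic CH2 next to the vinylic C1–H (the valencene-to-nootkatone pattern); C9 has no hydrogen and the tertiary C5–H is shielded by the quaternary C4, so the conjugated C2 ketone is expected.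

**Step 13**
Reactants: 18 methyl (1S,5S,6R,8aS)-5-[(3R)-5-{[tert-butyl(diphenyl)silyl]oxy}-3-methylpentyl]-1,5,6-trimethyl-3-oxo-1,2,3,5,6,7,8,8a-octahydronaphthalene-1-carboxylate
Product: 19 methyl (1S,5S,6R,8aS)-5-[(3R)-5-hydroxy-3-methylpentyl]-1,5,6-trimethyl-3-oxo-1,2,3,5,6,7,8,8a-octahydronaphthalene-1-carboxylate (CNP0157174.1)
Conditions: HF·pyridine, THF/pyridine, 0 °C to rt
Reagents that add atoms: none
Why: Fluoride cleavage of the silyl ether under mildly acidic, non-enolising conditions, so that the γ-epimerisable C5 and the methyl ester are untouched.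

**Compound list**
1 | (R)-5-methoxy-3-methyl-5-oxopentanoic acid | OC(=O)C[C@@H](C)CC(=O)OC | starting material
2 | methyl (R)-5-hydroxy-3-methylpentanoate | OCC[C@@H](C)CC(=O)OC | intermediate
3 | methyl (S)-5-iodo-3-methylpentanoate | ICC[C@@H](C)CC(=O)OC | intermediate
4 | (S)-5-iodo-3-methylpentan-1-ol | ICC[C@@H](C)CCO | intermediate
5 | (S)-tert-butyl[(5-iodo-3-methylpentyl)oxy]diphenylsilane | ICC[C@@H](C)CCO[Si](c1ccccc1)(c1ccccc1)C(C)(C)C | intermediate
6 | 2-methylcyclohex-2-en-1-one | CC1=CCCCC1=O | starting material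
7 | dimethylaluminium (R)-2,3-dimethylcyclohex-1-en-1-olate | C[Al](C)OC1=C(C)[C@H](C)CCC1 | intermediate
8 | (R)-[(2,3-dimethylcyclohex-1-en-1-yl)oxy]trimethylsilane | C[Si](C)(C)OC1=C(C)[C@H](C)CCC1 | intermediate
9 | lithium (R)-2,3-dimethylcyclohex-1-en-1-olate | [Li]OC1=C(C)[C@H](C)CCC1 | intermediate
10 | (2S,3R)-2-[(3R)-5-{[tert-butyl(diphenyl)silyl]oxy}-3-methylpentyl]-2,3-dimethylcyclohexan-1-one | O=C1CCC[C@@H](C)[C@]1(C)CC[C@@H](C)CCO[Si](c1ccccc1)(c1ccccc1)C(C)(C)C | intermediate
11 | potassium (5R,6S)-6-[(3R)-5-{[tert-butyl(diphenyl)silyl]oxy}-3-methylpentyl]-5,6-dimethylcyclohex-1-en-1-olate | [K]OC1=CCC[C@@H](C)[C@]1(C)CC[C@@H](C)CCO[Si](c1ccccc1)(c1ccccc1)C(C)(C)C | intermediate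
12 | (5R,6S)-6-[(3R)-5-{[tert-butyl(diphenyl)silyl]oxy}-3-methylpentyl]-5,6-dimethylcyclohex-1-en-1-yl trifluoromethanesulfonate | O=S(=O)(OC1=CCC[C@@H](C)[C@]1(C)CC[C@@H](C)CCO[Si](c1ccccc1)(c1ccccc1)C(C)(C)C)C(F)(F)F | intermediate
13 | tert-butyl{[(3R)-5-[(1S,6R)-1,6-dimethyl-2-vinylcyclohex-2-en-1-yl]-3-methylpentyl]oxy}diphenylsilane | C=CC1=CCC[C@@H](C)[C@]1(C)CC[C@@H](C)CCO[Si](c1ccccc1)(c1ccccc1)C(C)(C)C | intermediate
14 | methacrolein (2-methylprop-2-enal) | CC(=C)C=O | starting material
15 | (1S,5S,6R,8aS)-5-[(3R)-5-{[tert-butyl(diphenyl)silyl]oxy}-3-methylpentyl]-1,5,6-trimethyl-1,2,3,5,6,7,8,8a-octahydronaphthalene-1-carbaldehyde | O=C[C@@]1(C)CCC=C2[C@@H]1CC[C@@H](C)[C@]2(C)CC[C@@H](C)CCO[Si](c1ccccc1)(c1ccccc1)C(C)(C)C | intermediate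
16 | (1S,5S,6R,8aS)-5-[(3R)-5-{[tert-butyl(diphenyl)silyl]oxy}-3-methylpentyl]-1,5,6-trimethyl-1,2,3,5,6,7,8,8a-octahydronaphthalene-1-carboxylic acid | OC(=O)[C@@]1(C)CCC=C2[C@@H]1CC[C@@H](C)[C@]2(C)CC[C@@H](C)CCO[Si](c1ccccc1)(c1ccccc1)C(C)(C)C | intermediate
17 | methyl (1S,5S,6R,8aS)-5-[(3R)-5-{[tert-butyl(diphenyl)silyl]oxy}-3-methylpentyl]-1,5,6-trimethyl-1,2,3,5,6,7,8,8a-octahydronaphthalene-1-carboxylate | COC(=O)[C@@]1(C)CCC=C2[C@@H]1CC[C@@H](C)[C@]2(C)CC[C@@H](C)CCO[Si](c1ccccc1)(c1ccccc1)C(C)(C)C | intermediate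
18 | methyl (1S,5S,6R,8aS)-5-[(3R)-5-{[tert-butyl(diphenyl)silyl]oxy}-3-methylpentyl]-1,5,6-trimethyl-3-oxo-1,2,3,5,6,7,8,8a-octahydronaphthalene-1-carboxylate | COC(=O)[C@@]1(C)CC(=O)C=C2[C@@H]1CC[C@@H](C)[C@]2(C)CC[C@@H](C)CCO[Si](c1ccccc1)(c1ccccc1)C(C)(C)C | intermediate
19 | methyl (1S,5S,6R,8aS)-5-[(3R)-5-hydroxy-3-methylpentyl]-1,5,6-trimethyl-3-oxo-1,2,3,5,6,7,8,8a-octahydronaphthalene-1-carboxylate | COC(=O)[C@@]1(C)CC(=O)C=C2[C@@H]1CC[C@@H](C)[C@]2(C)CC[C@@H](C)CCO | target

**Step count and risks**
Total steps: 13. Longest linear sequence: 12 (steps 1–4, then 6–13); the ring B branch from 6 is 9 steps.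

Steps most likely to fail:

1. Step 9 (key cycloaddition). The exo topology may be lost (formyl endo on the opposite diene face, which the catalyst-selected enal face also allows), or the diene may oligomerise under the strongly acidic catalyst.

2. Step 12 (allylic oxidation). Hydrogen abstraction may compete at the tertiary allylic C5–H, leading to a transposed enone and loss of the C5 centre, or over-oxidation may occur. The fallback is a three-stage oxygen transposition from 17. Peracid epoxidation (mCPBA, NaHCO3, CH2Cl2) gives the C1–C10 epoxide of 17 F1. Phenylselenide (PhSeSePh, NaBH4, EtOH) opens it at the less hindered C1 to the C1-phenylseleno C10-hydroxy ester F2, and H2O2 then triggers selenoxide syn-elimination towards C2 to give the tertiary allylic alcohol with the C1=C2 alkene F3. Oxidative 1,3-transposition with pyridinium chlorochromate ([C5H5NH][CrO3Cl], CH2Cl2) should return to 18.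

3. Step 6 (enolate alkylation). C-alkylation of the hindered tetrasubstituted enolate by an unactivated primary iodide may be slow, which would let proton transfer to the product, alkylation at the other α-carbon and O-alkylation compete. The fallback uses a reactive allylic electrophile and sets C13 afterwards. But-3-yn-1-ol is silylated to tert-butyl(but-3-yn-1-yloxy)diphenylsilane F4. Zirconium-catalysed carboalumination (Me3Al, Cp2ZrCl2) followed by paraformaldehyde gives (2E)-5-{[tert-butyl(diphenyl)silyl]oxy}-3-methylpent-2-en-1-ol F5, and CBr4/PPh3 converts it into {[(3E)-5-bromo-3-methylpent-3-en-1-yl]oxy}(tert-butyl)diphenylsilane F6. Setting out from 8, the lithium enolate 9 (MeLi, THF) is alkylated with F6 to (2S,3R)-2-[(2E)-5-{[tert-butyl(diphenyl)silyl]oxy}-3-methylpent-2-en-1-yl]-2,3-dimethylcyclohexan-1-one F7. Catalyst-controlled hydrogenation of the trisubstituted alkene ([Ir(cod)(PHOX)]BArF, H2, CH2Cl2) should set C13 (R) and return to 10.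

**Further compounds**
F1 | step 12 | C1–C10 epoxide of 17 (epoxide face unassigned) | COC(=O)[C@@]1(C)CCC2OC23[C@@H]1CC[C@@H](C)[C@]3(C)CC[C@@H](C)CCO[Si](c1ccccc1)(c1ccccc1)C(C)(C)C
F2 | step 12 | C1-phenylseleno C10-hydroxy ester | COC(=O)[C@@]1(C)CCC([Se]c2ccccc2)C2(O)[C@@H]1CC[C@@H](C)[C@]2(C)CC[C@@H](C)CCO[Si](c1ccccc1)(c1ccccc1)C(C)(C)C
F3 | step 12 | tertiary allylic alcohol (C10–OH, C1=C2 alkene) | COC(=O)[C@@]1(C)CC=CC2(O)[C@@H]1CC[C@@H](C)[C@]2(C)CC[C@@H](C)CCO[Si](c1ccccc1)(c1ccccc1)C(C)(C)C
F4 | step 6 | tert-butyl(but-3-yn-1-yloxy)diphenylsilane | C#CCCO[Si](c1ccccc1)(c1ccccc1)C(C)(C)C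
F5 | step 6 | (2E)-5-{[tert-butyl(diphenyl)silyl]oxy}-3-methylpent-2-en-1-ol | OC/C=C(\C)CCO[Si](c1ccccc1)(c1ccccc1)C(C)(C)C
F6 | step 6 | {[(3E)-5-bromo-3-methylpent-3-en-1-yl]oxy}(tert-butyl)diphenylsilane | BrC/C=C(\C)CCO[Si](c1ccccc1)(c1ccccc1)C(C)(C)C
F7 | step 6 | (2S,3R)-2-[(2E)-5-{[tert-butyl(diphenyl)silyl]oxy}-3-methylpent-2-en-1-yl]-2,3-dimethylcyclohexan-1-one | O=C1CCC[C@@H](C)[C@]1(C)C/C=C(\C)CCO[Si](c1ccccc1)(c1ccccc1)C(C)(C)C
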